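**Retrosynthetic overview**
1. The strategy rests on the single stereogenic methine C–H. It carries one carbon of the phloroglucinol ring, C2 of the tetramethylcyclohexenedione enol ring (both sp2) and a CH2CH2Ph chain, so methine plus chain are the C3 unit and phenyl ring of allylbenzene.
2. The target comes from hydrogenolysis of four benzyl groups, preceded by Friedel–Crafts acylation of the last free arene carbon of the tetra-O-benzyl core with 3-phenylpropanoyl chloride.
3. The core comes from an enantioselective palladium 1,1-vinylarylation of allylbenzene (Heck insertion, hydride relay to a π-allyl complex, aryl transfer). The partners are the 2-iodo enol benzyl ether of syncarpic acid and the tris(benzyloxy)methylphenylboronic acid, and both methine–sp2 bonds form in this step.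
4. The iodide comes from syncarpic acid (Mitsunobu O-benzylation, NIS). The boronic acid comes from 2-methylphloroglucinol (perbenzylation, NBS, Li–Br exchange with borate trapping).
5. No ring is formed in the route: the cyclohexenedione ring, the phloroglucinol arene and both phenyl rings are bought intact.

Key step: step 6

Assumption: the target stereocentre is (R) by CIP analysis of the SMILES (cyclohexenedione C2 > arene carbon > CH2 > H); the sense of induction of the ligand in step 6 cannot be predicted, so the ligand enantiomer that favours the (R)-product is the one used.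

Step 1
Reactants: 1 syncarpic acid (2,2,4,4-tetramethylcyclohexane-1,3,5-trione)
Product: 2 3-(benzyloxy)-4,4,6,6-tetramethylcyclohex-2-ene-1,5-dione
Conditions: BnOH, PPh3, DIAD, THF, 0 °C → rt
Reagents that add atoms: benzyl alcohol, OCc1ccccc1
Why: Mitsunobu reaction: the vinylogous acid is acidic enough to protonate the betaine and its oxygen end attacks the benzyloxyphosphonium ion, which avoids the C2-benzylation expected from a benzyl halide and base, and the two enol oxygens are equivalent by symmetry.

Step 2
Reactants: 2 3-(benzyloxy)-4,4,6,6-tetramethylcyclohex-2-ene-1,5-dione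
Product: 3 3-(benzyloxy)-2-iodo-4,4,6,6-tetramethylcyclohex-2-ene-1,5-dione
Conditions: NIS, MeCN, 0 °C → rt, dark
Reagents that add atoms: N-iodosuccinimide, O=C1CCC(=O)N1I
Why: Electrophilic α-iodination of a vinylogous ester: C2 is the only nucleophilic carbon (C4 and C6 are quaternary), and loss of its proton restores the conjugated enol ether.

Step 3
Reactants: 4 2-methylphloroglucinol (2-methylbenzene-1,3,5-triol)
Product: 5 1,3,5-tris(benzyloxy)-2-methylbenzene
Conditions: BnBr (3.6 equiv), K2CO3, DMF, rt → 50 °C
Reagents that add atoms: benzyl bromide, BrCc1ccccc1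
Why: Williamson ether synthesis, in which a carbonate base in a polar aprotic solvent favours O- over C-benzylation of the phloroglucinol.

Step 4
Reactants: 5 1,3,5-tris(benzyloxy)-2-methylbenzene
Product: 6 1,3,5-tris(benzyloxy)-2-bromo-4-methylbenzene
Conditions: NBS (1.0 equiv), CH2Cl2, −40 → 0 °C, dark
Reagents that add atoms: N-bromosuccinimide, O=C1CCC(=O)N1Br
Why: Electrophilic aromatic bromination: the two free ring carbons are equivalent by symmetry, so one equivalent of NBS at low temperature should give a single monobromide, and the dark polar conditions suppress benzylic radical bromination.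

Step 5
Reactants: 6 1,3,5-tris(benzyloxy)-2-bromo-4-methylbenzene
Product: 9 [2,4,6-tris(benzyloxy)-3-methylphenyl]boronic acid, via [2,4,6-tris(benzyloxy)-3-methylphenyl]lithium 7 (not isolated), via lithium triisopropoxy[2,4,6-tris(benzyloxy)-3-methylphenyl]borate 8 (not isolated)
Conditions: B(OiPr)3 present from the start, n-BuLi, THF/toluene, −78 °C; then aq NH4Cl, 0 °C
Reagents that add atoms: triisopropyl borate, CC(C)OB(OC(C)C)OC(C)C; water, O
Why: Lithium–bromine exchange with in-situ borate quench: exchange at −78 °C is faster than benzylic deprotonation, the aryllithium is trapped as it forms, and the near-neutral work-up limits protodeboronation of the electron-rich boronic acid.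

Step 6
Reactants: 3 3-(benzyloxy)-2-iodo-4,4,6,6-tetramethylcyclohex-2-ene-1,5-dione; 9 [2,4,6-tris(benzyloxy)-3-methylphenyl]boronic acid; 10 allylbenzene
Product: 12 3-(benzyloxy)-4,4,6,6-tetramethyl-2-{(1R)-3-phenyl-1-[2,4,6-tris(benzyloxy)-3-methylphenyl]propyl}cyclohex-2-ene-1,5-dione, via cationic π-allylpalladium complex 11 (not isolated)
Conditions: Pd2(dba)3 (5 mol %), 4-tert-butyl-2-[5-(trifluoromethyl)pyridin-2-yl]-4,5-dihydrooxazole (12 mol %, whichever enantiomer gives (R)-12), Ag2CO3 (1.2 equiv), 10 (3 equiv), 9 (1.5 equiv, slow addition), DMA, 40 °C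
Reagents that add atoms: none
Why: Proposed new method: oxidative addition of Pd(0) into the C–I bond of 3 and iodide abstraction by Ag2CO3 should give a cationic (N,N)Pd–alkenyl species that inserts 10 with the alkenyl carbon on the terminal CH2, after which syn β-hydride elimination toward that CH2 and syn reinsertion move palladium onto it as the π-allyl complex 11 (allyl unit: methine carbon, C2 and C3 of the enol ether ring), which takes the aryl group from 9 and reductively eliminates at the methine. The closest known reaction types are the palladium-catalysed three-component 1,1-arylvinylation of terminal alkenes with alkenyl triflates and arylboronic acids, the enantioselective 1,1-diarylation of alkenes and the enantioselective redox-relay Heck reaction of cationic palladium, all shown only with far less hindered partners and not with a 2-iodo-3-alkoxyenone or a 2,6-dialkoxyarylboronic acid. No ring closes; the two new bonds are methine–C2 of the cyclohexenedione ring and methine–arene carbon. The one new stereocentre is under catalyst control: the pyridine–oxazoline ligand selects the face of 10 in the migratory insertion, the hydride relay is suprafacial as long as the alkene does not dissociate, and inner-sphere reductive elimination retains the C–Pd configuration. The hydride walk must end at the methine, which rests on the η3-allyl complex conjugated with the enol ether (further held by the C1 carbonyl oxygen) being a deeper sink than the dearomatised η3-benzyl complex at the PhCH2 end, the two being linked by reversible hydride shifts. C–C formation at the methine terminus follows because the other allyl terminus is the fully substituted C(OBn) next to a quaternary carbon, and direct Suzuki coupling is held back by the two flanking groups on each sp2 partner, the excess of 10 and the slow addition of 9.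

Step 7
Reactants: 12 3-(benzyloxy)-4,4,6,6-tetramethyl-2-{(1R)-3-phenyl-1-[2,4,6-tris(benzyloxy)-3-methylphenyl]propyl}cyclohex-2-ene-1,5-dione; 13 3-phenylpropanoyl chloride
Product: 15 3-(benzyloxy)-4,4,6,6-tetramethyl-2-{(1R)-3-phenyl-1-[2,4,6-tris(benzyloxy)-3-methyl-5-(3-phenylpropanoyl)phenyl]propyl}cyclohex-2-ene-1,5-dione, via 3-phenylpropanoyl trifluoromethanesulfonate 14 (not isolated)
Conditions: AgOTf, 2,6-di-tert-butyl-4-methylpyridine, CH2Cl2, −78 → −20 °C
Reagents that add atoms: none
Why: Friedel–Crafts acylation with an acyl triflate made in situ: the trialkoxyarene is nucleophilic enough to be acylated at its one free carbon without a strong Lewis acid, and the hindered base takes up the triflic acid so that the benzyl ethers, the vinylogous benzyl ester and the (R)-methine are not exposed to acid.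

Step 8
Reactants: 15 3-(benzyloxy)-4,4,6,6-tetramethyl-2-{(1R)-3-phenyl-1-[2,4,6-tris(benzyloxy)-3-methyl-5-(3-phenylpropanoyl)phenyl]propyl}cyclohex-2-ene-1,5-dione
Product: 16 3-hydroxy-4,4,6,6-tetramethyl-2-{(1R)-3-phenyl-1-[2,4,6-trihydroxy-3-methyl-5-(3-phenylpropanoyl)phenyl]propyl}cyclohex-2-ene-1,5-dione (CNP0236721.1)
Conditions: H2 (1 atm), 10% Pd/C, EtOAc, rt
Reagents that add atoms: none
Why: Catalytic hydrogenolysis cleaves the three aryl benzyl ethers and the vinylogous benzyl ester under neutral conditions, which should leave the hydrogen-bonded aryl ketone, the tetrasubstituted enol double bond and the hindered ring ketone untouched and supplies no acid or base to start retro-Michael racemisation of the (R)-methine or cyclodehydration to a xanthene.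

**Compound list**
1 | syncarpic acid (2,2,4,4-tetramethylcyclohexane-1,3,5-trione) | CC1(C)C(=O)CC(=O)C(C)(C)C1=O | starting material
2 | 3-(benzyloxy)-4,4,6,6-tetramethylcyclohex-2-ene-1,5-dione | O=C1C=C(OCc2ccccc2)C(C)(C)C(=O)C1(C)C | intermediate
3 | 3-(benzyloxy)-2-iodo-4,4,6,6-tetramethylcyclohex-2-ene-1,5-dione | IC1=C(OCc2ccccc2)C(C)(C)C(=O)C(C)(C)C1=O | intermediate
4 | 2-methylphloroglucinol (2-methylbenzene-1,3,5-triol) | Cc1c(O)cc(O)cc1O | starting material
5 | 1,3,5-tris(benzyloxy)-2-methylbenzene | Cc1c(OCc2ccccc2)cc(OCc2ccccc2)cc1OCc1ccccc1 | intermediate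
6 | 1,3,5-tris(benzyloxy)-2-bromo-4-methylbenzene | Cc1c(OCc2ccccc2)cc(OCc2ccccc2)c(Br)c1OCc1ccccc1 | intermediate
7 | [2,4,6-tris(benzyloxy)-3-methylphenyl]lithium (not isolated) | [Li]c1c(OCc2ccccc2)cc(OCc2ccccc2)c(C)c1OCc1ccccc1 | intermediate
8 | lithium triisopropoxy[2,4,6-tris(benzyloxy)-3-methylphenyl]borate (not isolated) | [Li+].CC(C)O[B-](OC(C)C)(OC(C)C)c1c(OCc2ccccc2)cc(OCc2ccccc2)c(C)c1OCc1ccccc1 | intermediate
9 | [2,4,6-tris(benzyloxy)-3-methylphenyl]boronic acid | Cc1c(OCc2ccccc2)cc(OCc2ccccc2)c(B(O)O)c1OCc1ccccc1 | intermediate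
10 | allylbenzene (prop-2-en-1-ylbenzene) | C=CCc1ccccc1 | starting material
11 | cationic π-allylpalladium complex (not isolated; allyl unit made up of the methine carbon, C2 and C3 of the enol ether ring; written in its η1 form at the methine, chiral ligand and counter-ion left out, palladium on the face later taken by the aryl group) | [Pd+][C@@H](CCc1ccccc1)C1=C(OCc2ccccc2)C(C)(C)C(=O)C(C)(C)C1=O | intermediate
12 | 3-(benzyloxy)-4,4,6,6-tetramethyl-2-{(1R)-3-phenyl-1-[2,4,6-tris(benzyloxy)-3-methylphenyl]propyl}cyclohex-2-ene-1,5-dione | Cc1c(OCc2ccccc2)cc(OCc2ccccc2)c([C@@H](CCc2ccccc2)C2=C(OCc3ccccc3)C(C)(C)C(=O)C(C)(C)C2=O)c1OCc1ccccc1 | intermediate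
13 | 3-phenylpropanoyl chloride | O=C(Cl)CCc1ccccc1 | starting material
14 | 3-phenylpropanoyl trifluoromethanesulfonate (not isolated) | O=C(CCc1ccccc1)OS(=O)(=O)C(F)(F)F | intermediate
15 | 3-(benzyloxy)-4,4,6,6-tetramethyl-2-{(1R)-3-phenyl-1-[2,4,6-tris(benzyloxy)-3-methyl-5-(3-phenylpropanoyl)phenyl]propyl}cyclohex-2-ene-1,5-dione | Cc1c(OCc2ccccc2)c(C(=O)CCc2ccccc2)c(OCc2ccccc2)c([C@@H](CCc2ccccc2)C2=C(OCc3ccccc3)C(C)(C)C(=O)C(C)(C)C2=O)c1OCc1ccccc1 | intermediate
16 | 3-hydroxy-4,4,6,6-tetramethyl-2-{(1R)-3-phenyl-1-[2,4,6-trihydroxy-3-methyl-5-(3-phenylpropanoyl)phenyl]propyl}cyclohex-2-ene-1,5-dione (CNP0236721.1) | Cc1c(O)c(C(=O)CCc2ccccc2)c(O)c([C@@H](CCc2ccccc2)C2=C(O)C(C)(C)C(=O)C(C)(C)C2=O)c1O | target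

**Total step count:** 8
**Longest linear sequence:** 6 steps (4 → 5 → 6 → 9 → 12 → 15 → 16)

**Steps most likely to fail**

1. Step 6 (Proposed new method).
 - What may go wrong:
  - Aryl transfer to the alkenylpalladium species before the alkene inserts (direct cross-coupling).
  - A hydride walk that runs to the benzylic end and takes the aryl group there.
  - Release of the diene after β-hydride elimination.
  - Silver- or base-induced protodeboronation.
  - C–H palladation of the neighbouring benzyl ether.
  - Slow aryl transfer to the crowded allyl complex.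
  - Weak facial control by the ligand.
 - Fallback (known Knoevenagel–Michael chemistry with resolution): it sets out from 1, 4 and 13 and comes back to the route at 16. Friedel–Crafts acylation of 4 with 13 (AlCl3, CH2Cl2/PhNO2) gives 1-(2,4,6-trihydroxy-3-methylphenyl)-3-phenylpropan-1-one F1. Knoevenagel condensation of 1 with commercial 3-phenylpropanal (piperidine, CH2Cl2, then dilute acid) gives 2,2,4,4-tetramethyl-6-(3-phenylpropylidene)cyclohexane-1,3,5-trione F2. Michael addition of the sodium phenolate of F1 through its one free ring carbon to F2 (NaH, THF, 0 °C → rt) gives the racemic target F3. Preparative HPLC on a chiral stationary phase separates it into 16 and the (S)-enantiomer of the target F4.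

2. Step 7.
 - What may go wrong:
  - Local acid build-up with loss of benzyl groups.
  - Ipso attack at the ring carbon that bears the methine, with C–C cleavage and loss of configuration.
  - Cyclisation of the acylating agent onto its own phenyl ring.
  - Ketene formation from the acylating agent by the base.
 - Fallback: it sets out from 12 and comes back at 15. Vilsmeier–Haack formylation (POCl3, DMF, 0 °C → rt; aq NaOAc) gives 2,4,6-tris(benzyloxy)-3-{(1R)-1-[2-(benzyloxy)-3,3,5,5-tetramethyl-4,6-dioxocyclohex-1-en-1-yl]-3-phenylpropyl}-5-methylbenzaldehyde F5. Addition of 2-phenylethylmagnesium bromide (THF, −78 °C) to the aldehyde, the only carbonyl group not shielded by a quaternary carbon, gives 3-(benzyloxy)-2-{(1R)-1-[2,4,6-tris(benzyloxy)-3-(1-hydroxy-3-phenylpropyl)-5-methylphenyl]-3-phenylpropyl}-4,4,6,6-tetramethylcyclohex-2-ene-1,5-dione F6 as a mixture of carbinol epimers. Dess–Martin oxidation then gives 15.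

3. Step 5.
 - What may go wrong:
  - Proton transfer from an OCH2Ph group to the aryllithium, followed by Wittig rearrangement.
  - Protodeboronation during work-up and storage.
 - Fallback: it sets out from 6 and comes back at 12. Miyaura borylation (Pd(OAc)2/SPhos, B2pin2, KOAc, dioxane, 80 °C) avoids both the organolithium and the aqueous liberation of the free acid. It gives 2-[2,4,6-tris(benzyloxy)-3-methylphenyl]-4,4,5,5-tetramethyl-1,3,2-dioxaborolane F7, which can be chromatographed and takes the place of 9 in step 6 to give 12.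

**Further compounds**
F1 | step 6 | 1-(2,4,6-trihydroxy-3-methylphenyl)-3-phenylpropan-1-one | Cc1c(O)cc(O)c(C(=O)CCc2ccccc2)c1O
F2 | step 6 | 2,2,4,4-tetramethyl-6-(3-phenylpropylidene)cyclohexane-1,3,5-trione | CC1(C)C(=O)C(=CCCc2ccccc2)C(=O)C(C)(C)C1=O
F3 | step 6 | racemic target | Cc1c(O)c(C(=O)CCc2ccccc2)c(O)c(C(CCc2ccccc2)C2=C(O)C(C)(C)C(=O)C(C)(C)C2=O)c1O
F4 | step 6 | (S)-enantiomer of the target | Cc1c(O)c(C(=O)CCc2ccccc2)c(O)c([C@H](CCc2ccccc2)C2=C(O)C(C)(C)C(=O)C(C)(C)C2=O)c1O
F5 | step 7 | 2,4,6-tris(benzyloxy)-3-{(1R)-1-[2-(benzyloxy)-3,3,5,5-tetramethyl-4,6-dioxocyclohex-1-en-1-yl]-3-phenylpropyl}-5-methylbenzaldehyde | Cc1c(OCc2ccccc2)c(C=O)c(OCc2ccccc2)c([C@@H](CCc2ccccc2)C2=C(OCc3ccccc3)C(C)(C)C(=O)C(C)(C)C2=O)c1OCc1ccccc1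
F6 | step 7 | 3-(benzyloxy)-2-{(1R)-1-[2,4,6-tris(benzyloxy)-3-(1-hydroxy-3-phenylpropyl)-5-methylphenyl]-3-phenylpropyl}-4,4,6,6-tetramethylcyclohex-2-ene-1,5-dione (carbinol epimers) | Cc1c(OCc2ccccc2)c(C(O)CCc2ccccc2)c(OCc2ccccc2)c([C@@H](CCc2ccccc2)C2=C(OCc3ccccc3)C(C)(C)C(=O)C(C)(C)C2=O)c1OCc1ccccc1
F7 | step 5 | 2-[2,4,6-tris(benzyloxy)-3-methylphenyl]-4,4,5,5-tetramethyl-1,3,2-dioxaborolane | Cc1c(OCc2ccccc2)cc(OCc2ccccc2)c(B2OC(C)(C)C(C)(C)O2)c1OCc1ccccc1
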